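**Plan**

1. Ring B is numbered C1 (aroyl carbon), C2 (OH), C3 (H), C4 (CH3), C5 (OMe), C6 (CH2OAc). The hard part is this pentasubstituted ring carrying a tetra-ortho-substituted diaryl ketone.
2. Retrosynthesis: first the C5 O–Me bond and the C2 O–H (as O–Si) are cut. Then ring B itself is cut at C1–C2 and C5–C6 into a 4-methyl-2-silyloxyfuran (C2–C5 with both oxygens) and an ynone (C1 and C6 with ring A, the ketone and the CH2OAc already in place). The ynone is cut at its C(=O)–C(sp) bond.
3. Enabling feature: the C2 and C5 oxygens are para, and the two carbon substituents sit on the adjacent C1/C6 with the acceptor carbonyl on C1. This is the imprint of a 2-oxyfuran/alkyne cycloaddition with ring opening, in which the furan ring oxygen becomes C5–O and the exocyclic oxygen becomes C2–O.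
4. Forward: the silyloxyfuran and the ynone are each made in one step. Ring B, the only ring that is built, arises in the key step with all six positions set and the two oxygens already differentiated (C2–OSi, C5–OH). O-methylation and desilylation finish the route.
5. Stereochemistry: the target has no stereocentre, and rotation about the aryl–carbonyl bonds is assumed fast, so it is achiral and nothing needs to be controlled. The two bridgehead stereocentres of the transient cycloadduct vanish on aromatisation.

Key step: step 3

**Route**

Step 1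
Reactants: 1 4-methylfuran-2(5H)-one
Product: 2 tert-butyldimethyl[(4-methylfuran-2-yl)oxy]silane
Conditions: TBSOTf (1.1 equiv), Et3N (1.3 equiv), CH2Cl2, 0 °C
Reagents that add atoms: tert-butyldimethylsilyl trifluoromethanesulfonate (TBSOTf), CC(C)(C)[Si](C)(C)OS(=O)(=O)C(F)(F)F
Why: Silyl triflate/amine soft enolisation of a butenolide (O-silylation, then γ-deprotonation) is the standard route to 2-silyloxyfurans, with the aromatic furan as the thermodynamic sink.

Step 2
Reactants: 3 2,6-dimethoxybenzoyl chloride; 4 prop-2-yn-1-yl acetate (propargyl acetate)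
Product: 5 4-(2,6-dimethoxyphenyl)-4-oxobut-2-yn-1-yl acetate
Conditions: PdCl2(PPh3)2 (2 mol %), CuI (4 mol %), Et3N (1.1 equiv), THF, rt
Reagents that add atoms: none
Why: Acyl Sonogashira coupling of a non-enolisable aroyl chloride with the copper acetylide of 4 should give the ynone directly, the primary acetate being inert to near-stoichiometric amine at room temperature.

Step 3
Reactants: 2 tert-butyldimethyl[(4-methylfuran-2-yl)oxy]silane; 5 4-(2,6-dimethoxyphenyl)-4-oxobut-2-yn-1-yl acetate
Product: 7 [3-(tert-butyldimethylsilyloxy)-2-(2,6-dimethoxybenzoyl)-6-hydroxy-5-methylphenyl]methyl acetate, via oxanorbornadiene cycloadduct 6 (not isolated)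
Conditions: 2 (1.5 equiv), PhMe, 80 °C, sealed tube
Reagents that add atoms: none
Why: A normal-electron-demand Diels–Alder reaction of the silyloxyfuran (diene C2–C5) with the ynone gives 6, whose C–O bridge bond at the silyloxy-bearing bridgehead ionises and, after a 1,2-H shift and tautomerisation, leaves the arene; the closest known reaction type is the cycloaddition–aromatisation of 2-silyloxyfurans with acetylenic esters and ketones to hydroquinone monosilyl ethers. Ring B is closed by an intermolecular, asynchronous [4+2] cycloaddition that forms the C1–C2 and C5–C6 bonds together. The two bridgehead stereocentres of 6 form as a racemate and are erased on aromatisation, so no stereocontrol is required. The step needs regioselectivity: the most nucleophilic furan carbon (C5, the γ-terminus of the silyl dienolate) must bond to the β-carbon of the ynone (the CH2OAc-bearing carbon), and this is secured by the matched push–pull polarisation, the ketone being the only acceptor on the alkyne. The same polarisation directs the ring opening, since only the silyloxy-bearing bridgehead stabilises a cation, so the silyl group stays on O–C2 and the free hydroxyl appears on C5.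

Step 4
Reactants: 7 [3-(tert-butyldimethylsilyloxy)-2-(2,6-dimethoxybenzoyl)-6-hydroxy-5-methylphenyl]methyl acetate
Product: 8 [3-(tert-butyldimethylsilyloxy)-2-(2,6-dimethoxybenzoyl)-6-methoxy-5-methylphenyl]methyl acetate
Conditions: Me3O·BF4 (1.5 equiv), Proton-sponge (1.6 equiv), CH2Cl2, 0 °C to rt
Reagents that add atoms: trimethyloxonium tetrafluoroborate, C[O+](C)C.F[B-](F)(F)F
Why: O-Methylation of a phenol with a Meerwein salt buffered by a non-nucleophilic base should hit the only free hydroxyl (C5–OH; C2–O is silylated) without generating a free phenoxide, so the ortho benzylic acetate is neither expelled (o-quinone methide) nor transferred to the phenol oxygen.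

Step 5
Reactants: 8 [3-(tert-butyldimethylsilyloxy)-2-(2,6-dimethoxybenzoyl)-6-methoxy-5-methylphenyl]methyl acetate
Product: 9 preacredinone A, [2-(2,6-dimethoxybenzoyl)-3-hydroxy-6-methoxy-5-methylphenyl]methyl acetate
Conditions: TBAF (1.1 equiv), AcOH (1.2 equiv), THF, 0 °C
Reagents that add atoms: none
Why: Fluoride cleavage of an aryl silyl ether, buffered with acetic acid so that the phenoxide is protonated at once and the primary acetate is spared, should free the C2–OH, which cannot form a quinone methide with the meta CH2OAc.

**Compound list**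

1 | 4-methylfuran-2(5H)-one | CC1=CC(=O)OC1 | starting material
2 | tert-butyldimethyl[(4-methylfuran-2-yl)oxy]silane | Cc1coc(O[Si](C)(C)C(C)(C)C)c1 | intermediate
3 | 2,6-dimethoxybenzoyl chloride | COc1cccc(OC)c1C(=O)Cl | starting material
4 | prop-2-yn-1-yl acetate | CC(=O)OCC#C | starting material
5 | 4-(2,6-dimethoxyphenyl)-4-oxobut-2-yn-1-yl acetate | COc1cccc(OC)c1C(=O)C#CCOC(C)=O | intermediate
6 | [1-(tert-butyldimethylsilyloxy)-2-(2,6-dimethoxybenzoyl)-5-methyl-7-oxabicyclo[2.2.1]hepta-2,5-dien-3-yl]methyl acetate (racemic, not isolated) | CC(=O)OCC1=C(C(=O)c2c(OC)cccc2OC)C2(O[Si](C)(C)C(C)(C)C)C=C(C)C1O2 | intermediate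
7 | [3-(tert-butyldimethylsilyloxy)-2-(2,6-dimethoxybenzoyl)-6-hydroxy-5-methylphenyl]methyl acetate | COc1cccc(OC)c1C(=O)c1c(O[Si](C)(C)C(C)(C)C)cc(C)c(O)c1COC(C)=O | intermediate
8 | [3-(tert-butyldimethylsilyloxy)-2-(2,6-dimethoxybenzoyl)-6-methoxy-5-methylphenyl]methyl acetate | COc1cccc(OC)c1C(=O)c1c(O[Si](C)(C)C(C)(C)C)cc(C)c(OC)c1COC(C)=O | intermediate
9 | preacredinone A, [2-(2,6-dimethoxybenzoyl)-3-hydroxy-6-methoxy-5-methylphenyl]methyl acetate | COc1cccc(OC)c1C(=O)c1c(O)cc(C)c(OC)c1COC(C)=O | target

**Step count**

Total steps: 5. Longest linear sequence: 4 steps (steps 1, 3, 4, 5, or 2, 3, 4, 5).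

**Steps most likely to fail**

Step 3 (key step). The internal, singly activated alkyne may react too slowly. The silyloxyfuran could then be consumed by open-chain vinylogous Michael addition without ring closure, or decay thermally before cycloaddition. The fallback sets out from ynone 5 and returns to the route at target 9, replacing the [4+2] logic by a chromium-templated [3+2+1] benzannulation. Isopropenyllithium is added to Cr(CO)6 and the acyl chromate is O-methylated with Me3O·BF4 to give pentacarbonyl[methoxy(prop-1-en-2-yl)carbene]chromium(0) F1. Dötz benzannulation of F1 with 5 (THF, 50 °C) should give the tricarbonylchromium complex of the target F2. In it the carbene carbon becomes C5 with its OMe, the isopropenyl carbons become C4 and C3, a CO ligand becomes C2–OH, and the bulkier aroyl-bearing alkyne carbon is placed next to the new hydroxyl. Exposure of F2 to air and light should release 9 directly.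

Step 4. The hindered C5–OH, flanked by CH3 and CH2OAc, may methylate incompletely. Any phenoxide that builds up can expel the ortho acetate as an o-quinone methide or take over the acetyl group. The fallback sets out from 3 (with 2) and returns at 8. It carries the benzylic oxygen through cycloaddition and methylation as an ether that cannot leave.
- Acyl Sonogashira coupling of 3 with commercial 4-methoxybenzyl propargyl ether should give 1-(2,6-dimethoxyphenyl)-4-[(4-methoxybenzyl)oxy]but-2-yn-1-one F3.
- Cycloaddition–aromatisation of F3 with 2 (PhMe, 80 °C) should give [2-(tert-butyldimethylsilyloxy)-5-hydroxy-6-{[(4-methoxybenzyl)oxy]methyl}-4-methylphenyl](2,6-dimethoxyphenyl)methanone F4.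
- Ordinary methylation (MeI, K2CO3, acetone) should give [2-(tert-butyldimethylsilyloxy)-5-methoxy-6-{[(4-methoxybenzyl)oxy]methyl}-4-methylphenyl](2,6-dimethoxyphenyl)methanone F5.
- DDQ (CH2Cl2/pH 7 buffer) should release [2-(tert-butyldimethylsilyloxy)-6-(hydroxymethyl)-5-methoxy-4-methylphenyl](2,6-dimethoxyphenyl)methanone F6, which may sit partly as its cyclic hemiketal.
- Acetylation of F6 (Ac2O, pyridine, DMAP) through the open form should give 8.

Step 2. The γ-acetoxy ynone may isomerise under the amine to allenic products or suffer conjugate addition, and the hindered acyl–palladium species may decarbonylate. The fallback sets out from 4 and returns at 5, forming the C–C bond at the alcohol oxidation level. Zinc triflate/triethylamine-mediated addition of 4 to 2,6-dimethoxybenzaldehyde (PhMe, rt) should give racemic 4-(2,6-dimethoxyphenyl)-4-hydroxybut-2-yn-1-yl acetate F7. Neutral oxidation of F7 with MnO2 (CH2Cl2, rt) should give 5.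

**Further compounds**

F1 | step 3 | pentacarbonyl[methoxy(prop-1-en-2-yl)carbene]chromium(0) | COC(C(C)=C)=[Cr](=C=O)(=C=O)(=C=O)(=C=O)=C=O
F2 | step 3 | tricarbonylchromium(0) η6-complex of 9 on ring B (written as separate fragments) | COc1cccc(OC)c1C(=O)c1c(O)cc(C)c(OC)c1COC(C)=O.[Cr].[C-]#[O+].[C-]#[O+].[C-]#[O+]
F3 | step 4 | 1-(2,6-dimethoxyphenyl)-4-[(4-methoxybenzyl)oxy]but-2-yn-1-one | COc1ccc(COCC#CC(=O)c2c(OC)cccc2OC)cc1
F4 | step 4 | [2-(tert-butyldimethylsilyloxy)-5-hydroxy-6-{[(4-methoxybenzyl)oxy]methyl}-4-methylphenyl](2,6-dimethoxyphenyl)methanone | COc1ccc(COCc2c(O)c(C)cc(O[Si](C)(C)C(C)(C)C)c2C(=O)c2c(OC)cccc2OC)cc1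
F5 | step 4 | [2-(tert-butyldimethylsilyloxy)-5-methoxy-6-{[(4-methoxybenzyl)oxy]methyl}-4-methylphenyl](2,6-dimethoxyphenyl)methanone | COc1ccc(COCc2c(OC)c(C)cc(O[Si](C)(C)C(C)(C)C)c2C(=O)c2c(OC)cccc2OC)cc1
F6 | step 4 | [2-(tert-butyldimethylsilyloxy)-6-(hydroxymethyl)-5-methoxy-4-methylphenyl](2,6-dimethoxyphenyl)methanone | OCc1c(OC)c(C)cc(O[Si](C)(C)C(C)(C)C)c1C(=O)c1c(OC)cccc1OC
F7 | step 2 | 4-(2,6-dimethoxyphenyl)-4-hydroxybut-2-yn-1-yl acetate (racemic) | COc1cccc(OC)c1C(O)C#CCOC(C)=O
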